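At early times the birch run loses substrate in proportion to what stands: ln(charged/left) over time gives 0.468 min⁻¹ from the first reading and 0.444 min⁻¹ from the last, and with a scatter of 0.5 percentage points the first of these is loose.

- birch: substrate 0.060 M; acid 1.2 mM; run made earlier
- flask: substrate 0.12 M; acid 1.20 mM; time 6.0 min

birch run (percent of the substrate charged)

| time / s | substrate / % | target / % |
|---|---|---|
| 10.0 | 92.5 | 4.9 |
| 15.0 | 89.0 | 6.9 |
| 20.0 | 85.7 | 9.6 |
| 30.0 | 79.4 | 14.6 |
| 40.0 | 74.4 | 17.5 |

(each reading ± 0.5 percentage points)

- acid is the free proton; pH is minus the decimal logarithm of its molar concentration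

1. part of the substrate that has reacted at 6.0 min
2. pH of the solution at 6.0 min

Read from that last value, 1.56 min is the apparent substrate half-life of the birch run, the time in which substrate halves if its loss stays first order; I assume that it does, as a pseudo-first-order loss at a steady acid level. Is the acid steady? At the last birch reading 4.86 mM of material is unseen, more than the 1.2 mM of acid charged, so that gap is no one-for-one loss of acid, and I hold the pH flat at the value the charge gives.

The flask has the same acid and twice the substrate. First order leaves the half-life unchanged, though the birch run cannot test that. The substrate reacted then starts at a slope of 0.444 min⁻¹, reaches half at 1.56 min, has a quarter left at 3.12 min, and bends toward complete reaction. At 6.0 min I expect 6.98% left, so 93.0% reacted.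

The forecast gives 93% (82% to 96%) and pH 2.92 (2.88 to 3.1), on the ground: “Acid looks like a catalyst”. The flask gives 92.1% reacted and pH 2.92.

    substrate + acid → weak acid + acid + target (k = 4.30 M⁻¹ s⁻¹)
    weak acid ⇌ conjugate base + acid, settled at all times (K = 6.30 × 10⁻⁸ M)
    substrate → weak acid + target (k = 3.20 × 10⁻⁴ s⁻¹)
    weak acid → by-product carried off (k = 0.00380 s⁻¹)
    2 substrate → homo dimer (k = 0.0200 M⁻¹ s⁻¹)
    target ⇌ isomer of the product (K = 0.190, k = 6.50 × 10⁻⁴ s⁻¹)

In the flask at 1.41 min, the step with acid gives substrate a half-life of 2.2 min, far shorter than the 36 min of the step without acid, which is long against the 6.0 min of the flask. Doubling the substrate and nothing else lifts the part reacted at the last birch reading, without scatter, from 26.1% to 31.5%, so the apparent half-life is not the same at the two charges. Reckoned with it, the flask keeps 6.98% against the 7.9% found, and a neighbour with the same charges read at 4.0 min keeps 16.9%, where that neighbour holds 16%.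

The data were computed from invented constants; the scatter is artificial.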